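**Retrosynthetic overview**

1. The route rests on ring B (C5–C10, drimane numbering). Its para-related C6 and C9 carbons, the C8 and C10 methyls and the C7=C8 alkene are the pattern of 2,6-dimethyl-1,4-benzoquinone, used as its C6 monoketal so that C9 (ketone) and C6 (ketal) react separately.
2. Key disconnection: ring A (C1–C4) is added across C5=C10 by a catalytic enantioselective Diels–Alder reaction with a 2-silyloxybutadiene (bonds C4–C5 and C1–C10). This sets C10 and puts oxygen on C3.
3. C9=O becomes C9=CH2 (Wittig) and then C9(H)–C11H2OH by hydroboration anti to the C10 methyl. The aryl ether comes from a Mitsunobu reaction with umbelliferone.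
4. The C6 ketal is turned into a Δ5 enol ether. This directs C4 gem-dimethylation through the C3 dienolate and lets C5–H be set trans by kinetic protonation. C3–OH is set axial by L-Selectride, and C6 is re-oxidised last.
5. Ring order: B (from the arene, step 1), then A (step 3).

Key step: step 3

**Remarks on the chemistry**

- Drimane numbering is used. The target is (3S,5S,9R,10S). "Syn" and "anti" mean the same or the opposite face as the C10 methyl.
- The catalyst enantiomer in step 3 is the one that gives the C10 configuration drawn for 5. The α-methylated enone has no α-C–H for two-point binding, so the sense has to be assigned on the adduct and the antipodal catalyst used if needed.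
- The C6 carbinol in 12–17 is drawn as the expected 6-OH syn epimer; the other epimer would converge in step 13. The two hindered hydroxyls of 13 may be O-borylated transiently in step 11 and are freed in the oxidative work-up.
- C5 is not left to base equilibration, because a trans preference is not assured for a 4,4,10-trimethyl-6-oxo decalin. It is set by kinetic protonation in step 8.

**Route**

Step 1
Reactants: 1 4-methoxy-2,6-dimethylphenol
Product: 2 4,4-dimethoxy-2,6-dimethylcyclohexa-2,5-dien-1-one
Conditions: PhI(OAc)2, MeOH, 0 °C
Reagents that add atoms: methanol, CO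
Why: Oxidative dearomatisation of a p-methoxyphenol with an aryl-λ3-iodane, in which methanol traps the phenoxenium-type intermediate at C4 to give the quinone monoketal whose ketal carbon becomes C6.

Step 2
Reactants: 3 but-3-en-2-one
Product: 4 2-(triisopropylsilyloxy)buta-1,3-diene
Conditions: TIPSOTf, Et3N, Et2O, 0 °C → rt
Reagents that add atoms: triisopropylsilyl trifluoromethanesulfonate, CC(C)[Si](C(C)C)(C(C)C)OS(=O)(=O)C(F)(F)F
Why: Soft enolisation and O-silylation of the methyl ketone (silyl enol ether formation) gives the 2-silyloxy diene.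

Step 3
Reactants: 2 4,4-dimethoxy-2,6-dimethylcyclohexa-2,5-dien-1-one; 4 2-(triisopropylsilyloxy)buta-1,3-diene
Product: 5 cis-fused Diels–Alder adduct (C9 ketone; C6 dimethyl ketal; C7=C8–CH3; C2=C3 enol silane with OTIPS on C3; C5–H syn to C10–CH3)
Conditions: B-(o-tolyl)oxazaborolidinium triflimide from α,α-diphenylprolinol and Tf2NH (20 mol %), 4 (3 equiv), CH2Cl2, −78 → −20 °C
Reagents that add atoms: none
Why: The catalyst binds the lone C9 carbonyl and the enone undergoes a concerted, asynchronous [4+2] cycloaddition in which the CH2 terminus next to the silyloxy carbon of 4 bonds to the β-carbon C5 and the vinyl terminus to the α-carbon C10, so oxygen lands on C3. The closest known reaction type is the chiral-Lewis-acid-catalysed Diels–Alder reaction of 1,4-quinone monoketals with 2-silyloxydienes. Ring A closes by intermolecular cycloaddition, both new bonds (C4–C5 and C1–C10) forming suprafacially across C5=C10, which makes C5–H and C10–CH3 cis. C10 is set by the catalyst, which must pick one of the two enantiotopic alkene faces; C5 follows from suprafaciality and is re-set on purpose in step 8. The step needs site selectivity (the C6 ketal leaves only the C9 enone activated), regioselectivity (diene polarisation) and enantioface selectivity; because the α-methyl and the neighbouring ketal slow the dienophile, a strongly activating cationic catalyst and excess diene are used.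

Step 4
Reactants: 5 cis-fused Diels–Alder adduct
Product: 6 cis-fused 9-methylene ketal (C9=C11H2; C6 dimethyl ketal; C7=C8–CH3; C2=C3–OTIPS)
Conditions: Ph3PCH3Br, KOt-Bu, toluene, 90 °C
Reagents that add atoms: methyltriphenylphosphonium bromide, C[P+](c1ccccc1)(c1ccccc1)c1ccccc1.[Br-]
Why: Wittig methylenation at C9, which is the only carbonyl at this stage (C3 is an enol silane, C6 a ketal) and is non-enolisable, so forcing conditions should cause no side reaction.

Step 5
Reactants: 6 cis-fused 9-methylene ketal
Product: 7 6-methoxy Δ5 enol ether (C5=C6–OMe; C7=C8–CH3; C9=C11H2; C2=C3–OTIPS; C10 the only stereocentre)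
Conditions: PPTS (5 mol %), 5 Å MS, toluene, 70 °C
Reagents that add atoms: none
Why: Acid-catalysed loss of methanol from a ketal to its enol ether, where reversible proton loss from the readily formed dienyl oxocarbenium ion should lead to the more substituted, linearly conjugated C5=C6 isomer and so erase the cis C5 centre.

Step 6
Reactants: 7 6-methoxy Δ5 enol ether
Product: 8 6-methoxy-13,14-dinordrima-5,7,9(11)-trien-3-one
Conditions: TBAF, AcOH, THF, 0 °C → rt
Reagents that add atoms: none
Why: Fluoride-induced desilylation of the enol silane with buffered protonation at C2 frees the C3 ketone, while the methyl enol ether is inert to fluoride.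

Step 7
Reactants: 8 6-methoxy-13,14-dinordrima-5,7,9(11)-trien-3-one
Product: 9 6-methoxydrima-5,7,9(11)-trien-3-one (4,4-dimethyl)
Conditions: KOt-Bu (2.3 equiv), MeI, t-BuOH/THF, 0 °C → rt
Reagents that add atoms: iodomethane, CI
Why: Exhaustive α-methylation through the extended thermodynamic dienolate O–C3=C4–C5=C6 (the classical Δ4-3-ketone to 4,4-dimethyl-Δ5-3-ketone alkylation), which all tautomers of 8 share and which alkylates twice at C4 before the C2 enolate can form.

Step 8
Reactants: 9 6-methoxydrima-5,7,9(11)-trien-3-one
Product: 10 trans-fused drima-7,9(11)-diene-3,6-dione (C5–H anti to C10–CH3)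
Conditions: 0.5 M aq. oxalic acid, THF, 0 °C
Reagents that add atoms: water, O
Why: Enol ether hydrolysis by rate-limiting axial C-protonation at C5 from the face anti to the axial C10 and C4 methyls (as electrophiles add to Δ5 steroids) should set the trans ring fusion kinetically, and the weak acid at 0 °C should not re-enolise the hindered C6 ketone.

Step 9
Reactants: 10 trans-fused drima-7,9(11)-diene-3,6-dione
Product: 12 6-hydroxydrima-7,9(11)-dien-3-one (6-OH syn to C10–CH3), via lithium C3-enolate 11 (not isolated)
Conditions: LiHMDS (1.1 equiv), THF, −78 °C; then DIBAL-H, −78 °C; Rochelle salt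
Reagents that add atoms: none
Why: In situ protection of the C3 ketone as its lithium enolate (kinetic deprotonation at the unhindered C2 methylene) lets DIBAL-H reduce only the C6 dienone by 1,2-addition, with hydride expected anti to the two axial methyls; the C6 configuration is immaterial because C6 is re-oxidised in step 13.

Step 10
Reactants: 12 6-hydroxydrima-7,9(11)-dien-3-one
Product: 13 drima-7,9(11)-diene-3,6-diol (3-OH axial and anti to C10–CH3)
Conditions: L-Selectride, THF, −78 °C; then H2O
Reagents that add atoms: none
Why: Bulky-hydride reduction of a 4,4-dimethyl-3-ketone in a trans-decalin goes by equatorial attack (the axial path is blocked by the C1 and C5 axial hydrogens) and should give the axial C3 alcohol, as with 3-oxo-triterpenoids, and no conjugate acceptor is left in the molecule.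

Step 11
Reactants: 13 drima-7,9(11)-diene-3,6-diol
Product: 15 drim-7-ene-3,6,11-triol (C9–H anti and C11 syn to C10–CH3), via C11-borane 14 (not isolated)
Conditions: 9-BBN, THF, 0 → 50 °C; then NaOH, H2O2, 0 °C
Reagents that add atoms: hydrogen peroxide, OO
Why: Hydroboration–oxidation, in which 9-BBN selects the terminal 1,1-disubstituted alkene (boron on C11) and delivers hydrogen to C9 from the face anti to the axial C10 methyl of the trans-fused ring, setting C9.

Step 12
Reactants: 15 drim-7-ene-3,6,11-triol; 16 umbelliferone (7-hydroxycoumarin)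
Product: 17 7-[(3,6-dihydroxydrim-7-en-11-yl)oxy]coumarin
Conditions: PPh3, DIAD, THF, 0 °C → rt
Reagents that add atoms: none
Why: Mitsunobu etherification of the acidic phenol should engage only the primary C11 hydroxyl, since the axial neopentyl C3–OH and the C6–OH flanked by two syn-axial methyls are too hindered to be activated, and with C6 still a carbinol C9–H is not acidified toward elimination.

Step 13
Reactants: 17 7-[(3,6-dihydroxydrim-7-en-11-yl)oxy]coumarin
Product: 18 ferocaulidin
Conditions: activated MnO2 (excess), CH2Cl2, rt
Reagents that add atoms: none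
Why: MnO2 oxidises only the allylic C6 carbinol (helped by relief of its 1,3-diaxial strain) and leaves the saturated C3–OH, the aryl ether and the coumarin alone, and the neutral conditions should preserve the C5 and C9 centres next to the new enone.

**Compound list**

1 | 4-methoxy-2,6-dimethylphenol | COc1cc(C)c(O)c(C)c1 | starting material
2 | 4,4-dimethoxy-2,6-dimethylcyclohexa-2,5-dien-1-one | CC1=CC(OC)(OC)C=C(C)C1=O | intermediate
3 | but-3-en-2-one | CC(=O)C=C | starting material
4 | 2-(triisopropylsilyloxy)buta-1,3-diene | C=CC(=C)O[Si](C(C)C)(C(C)C)C(C)C | intermediate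
5 | cis-fused Diels–Alder adduct (C9 ketone, C6 dimethyl ketal, C2=C3–OTIPS) | CC1=CC(OC)(OC)[C@H]2CC(O[Si](C(C)C)(C(C)C)C(C)C)=CC[C@@]2(C)C1=O | intermediate
6 | cis-fused 9-methylene ketal | CC1=CC(OC)(OC)[C@H]2CC(O[Si](C(C)C)(C(C)C)C(C)C)=CC[C@@]2(C)C1=C | intermediate
7 | 6-methoxy Δ5 enol ether with C2=C3–OTIPS | CC1=CC(OC)=C2CC(O[Si](C(C)C)(C(C)C)C(C)C)=CC[C@@]2(C)C1=C | intermediate
8 | 6-methoxy-13,14-dinordrima-5,7,9(11)-trien-3-one | CC1=CC(OC)=C2CC(=O)CC[C@@]2(C)C1=C | intermediate
9 | 6-methoxydrima-5,7,9(11)-trien-3-one | CC1=CC(OC)=C2C(C)(C)C(=O)CC[C@@]2(C)C1=C | intermediate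
10 | trans-fused drima-7,9(11)-diene-3,6-dione | CC1=CC(=O)[C@@H]2C(C)(C)C(=O)CC[C@@]2(C)C1=C | intermediate
11 | lithium C2=C3 enolate of 10 (not isolated) | CC1=CC(=O)[C@@H]2C(C)(C)C([O-])=CC[C@@]2(C)C1=C.[Li+] | intermediate
12 | 6-hydroxydrima-7,9(11)-dien-3-one | CC1=C[C@H](O)[C@@H]2C(C)(C)C(=O)CC[C@@]2(C)C1=C | intermediate
13 | drima-7,9(11)-diene-3,6-diol | CC1=C[C@H](O)[C@@H]2C(C)(C)[C@@H](O)CC[C@@]2(C)C1=C | intermediate
14 | C11-(9-borabicyclo[3.3.1]nonan-9-yl) borane of 13 (not isolated) | CC1=C[C@H](O)[C@@H]2C(C)(C)[C@@H](O)CC[C@@]2(C)[C@@H]1CB1C2CCCC1CCC2 | intermediate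
15 | drim-7-ene-3,6,11-triol | CC1=C[C@H](O)[C@@H]2C(C)(C)[C@@H](O)CC[C@@]2(C)[C@@H]1CO | intermediate
16 | umbelliferone | Oc1ccc2ccc(=O)oc2c1 | starting material
17 | 7-[(3,6-dihydroxydrim-7-en-11-yl)oxy]coumarin | CC1=C[C@H](O)[C@@H]2C(C)(C)[C@@H](O)CC[C@@]2(C)[C@@H]1COc1ccc2ccc(=O)oc2c1 | intermediate
18 | ferocaulidin | CC1=CC(=O)[C@@H]2C(C)(C)[C@@H](O)CC[C@@]2(C)[C@@H]1COc1ccc2ccc(=O)oc2c1 | target

**Step count**

Total: 13 steps. Longest linear sequence: 12 steps (steps 1 and 3–13; step 2 is a one-step branch).

**Steps most likely to fail**

Step 3. The α-methylated enone flanked by the ketal may react too slowly, or the catalyst may discriminate poorly between the enantiotopic faces. Fallback: setting out from 2 and 4, the cycloaddition is run without a chiral catalyst under high pressure (12 kbar, CH2Cl2, rt) to give the racemic adduct F1, which is resolved by preparative chromatography on a chiral stationary phase; the matching enantiomer is 5 and the route continues at step 4.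

Step 5. Under acid the oxocarbenium ion may lose a proton from the C8 methyl instead of C5, or the exocyclic methylene may drift into ring conjugation. Fallback: setting out from 6, the ketal alone is hydrolysed (PPTS, acetone/H2O, 0 °C) to the cis-fused 9-methylene 6-ketone F2 with the enol silane intact; kinetic deprotonation at C5 (KHMDS, THF/DMPU, −78 °C) and O-methylation of the hindered potassium dienolate with methyl triflate then give 7, where the route is rejoined.

Step 9. Incomplete or misdirected enolisation would let DIBAL-H reduce the C3 ketone to the wrong (equatorial) alcohol or exchange C5–H. Fallback: setting out from 9, whose only carbonyl is C3, the ketone is silylated (TIPSOTf, Et3N) to the C2=C3 enol silane F3; the methyl enol ether is hydrolysed selectively (aq. oxalic acid, THF, 0 °C) to the trans-fused 6-ketone F4; DIBAL-H gives the 6-carbinol F5; TBAF/AcOH then frees the ketone and returns to 12.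

**Further compounds**

F1 | step 3 | racemic adduct (5 together with its enantiomer; SMILES of the enantiomer) | CC1=CC(OC)(OC)[C@@H]2CC(O[Si](C(C)C)(C(C)C)C(C)C)=CC[C@]2(C)C1=O
F2 | step 5 | cis-fused 9-methylene 6-ketone with C2=C3–OTIPS | CC1=CC(=O)[C@H]2CC(O[Si](C(C)C)(C(C)C)C(C)C)=CC[C@@]2(C)C1=C
F3 | step 9 | C2=C3 triisopropylsilyl enol ether of 9 | CC1=CC(OC)=C2C(C)(C)C(O[Si](C(C)C)(C(C)C)C(C)C)=CC[C@@]2(C)C1=C
F4 | step 9 | trans-fused drima-7,9(11)-dien-6-one with C2=C3–OTIPS | CC1=CC(=O)[C@@H]2C(C)(C)C(O[Si](C(C)C)(C(C)C)C(C)C)=CC[C@@]2(C)C1=C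
F5 | step 9 | 6-hydroxy analogue of F4 (6-OH syn to C10–CH3) | CC1=C[C@H](O)[C@@H]2C(C)(C)C(O[Si](C(C)C)(C(C)C)C(C)C)=CC[C@@]2(C)C1=C
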